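Locants: ring C1 (carbinol carbon) to C14, with C4=C5 (E), C6H2, C7=C8 (Z), C11=C12 (E) and methyls on C4, C8, C12. The side chain is C1′H(CH3)–C2′H2–C3′H2–C4′H=C5′(CH3)–C6′H2OH.
Cuts, in retrosynthetic order: C3′–C4′; then ring bond C5–C6 together with C4–CH3; then C2–C3, C1′–C2′, C1–C14 and C13–C14. This leaves nerol (C6–C13), crotonaldehyde (C2, C1, C1′ and its CH3), a vinyl, a propynyl and C1 units.
Enabling feature: in the 14-membered ring the doubly allylic C6H2 joins C5H=C4(CH3) (E) to C7H=C8(CH3) (Z). A 2-methylalk-1-enyl CH bonded to a primary allyl carbon is what syn CH3–metal addition to a terminal alkyne C4≡C5 followed by allylation would leave, and C6–C8 is the Z-allyl end of nerol.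
Forward: nerol is extended to a C14 borane and coupled to give a trisubstituted allylic alcohol. Epoxide chemistry then builds C1/C1′ and both arms, giving the unprotected acyclic alkynyl allylic alcohol 19. The only ring is closed in step 13 and the side chain is finished last.
Stereochemistry: C1 comes from Sharpless epoxidation with D-(−)-DET and C1′ from SN2 inversion at the epoxide CH. Z-C7=C8 comes from nerol, E-C11=C12 from the SeO2 oxidation, and E-C4=C5 and E-C4′=C5′ from syn methylalumination.

Key step: step 13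

Remark: TBSO stands for tert-butyldimethylsilyloxy; crotonaldehyde is taken as its commercial E isomer.

Step 1
Reactants: 1 nerol
Product: 2 neryl TBS ether
Conditions: TBSCl, imidazole, CH2Cl2, 0 °C to rt
Reagents that add atoms: tert-butyldimethylsilyl chloride, CC(C)(C)[Si](C)(C)Cl
Why: Imidazole-promoted silyl ether formation on a primary allylic alcohol should leave the Z alkene untouched.

Step 2
Reactants: 2 neryl TBS ether
Product: 3 (2E,6Z)-8-(TBSO)-2,6-dimethylocta-2,6-dien-1-ol
Conditions: SeO2 (cat.), tBuOOH, CH2Cl2, 0 °C to rt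
Reagents that add atoms: tert-butyl hydroperoxide (oxygen atom, relayed through SeO2), CC(C)(C)OO
Why: The Riley allylic oxidation (ene reaction, then [2,3]-sigmatropic shift) should attack the more electron-rich terminal isopropylidene group at the methyl trans to the chain, which fixes the E geometry of the future C11=C12.

Step 3
Reactants: 3 (2E,6Z)-8-(TBSO)-2,6-dimethylocta-2,6-dien-1-ol
Product: 4 (2E,6Z)-8-(TBSO)-2,6-dimethylocta-2,6-dienal
Conditions: MnO2, CH2Cl2, rt
Reagents that add atoms: none
Why: MnO2 oxidation is selective for allylic alcohols and should give the enal without change of either alkene geometry or loss of the silyl ether.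

Step 4
Reactants: 4 (2E,6Z)-8-(TBSO)-2,6-dimethylocta-2,6-dienal
Product: 5 tert-butyl{[(2Z,6E)-3,7-dimethylnona-2,6,8-trien-1-yl]oxy}dimethylsilane
Conditions: Ph3PCH3Br, KOtBu, THF, 0 °C
Reagents that add atoms: methyltriphenylphosphonium bromide, C[P+](c1ccccc1)(c1ccccc1)c1ccccc1.[Br-]
Why: Wittig methylenation with the non-stabilised ylide should turn the enal into the terminal 1,3-diene and bring in C14.

Step 5
Reactants: 6 (E)-crotonaldehyde
Product: 7 (2Z)-2-iodobut-2-enal
Conditions: I2, K2CO3, DMAP (cat.), THF/H2O, rt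
Reagents that add atoms: iodine, [I][I]
Why: Nucleophile-catalysed α-iodination of an enal (Baylis–Hillman-type addition of DMAP, iodination, elimination) should give the more stable Z iodoenal, with CH3 trans to CHO.

Step 6
Reactants: 7 (2Z)-2-iodobut-2-enal
Product: 8 (2Z)-2-iodobut-2-en-1-ol
Conditions: NaBH4, MeOH, 0 °C
Reagents that add atoms: none
Why: Borohydride 1,2-reduction of the aldehyde should leave the vinyl iodide and its geometry intact.

Step 7
Reactants: 5 tert-butyl{[(2Z,6E)-3,7-dimethylnona-2,6,8-trien-1-yl]oxy}dimethylsilane; 8 (2Z)-2-iodobut-2-en-1-ol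
Product: 10 (2E)-2-[(3E,7Z)-9-(TBSO)-3,7-dimethylnona-3,7-dien-1-yl]but-2-en-1-ol, via B-alkyl-9-BBN borane 9 (not isolated)
Conditions: 9-BBN, THF, 0 °C to rt; then 8, PdCl2(dppf) (cat.), AsPh3 (cat.), Cs2CO3, DMF/H2O, rt
Reagents that add atoms: none
Why: 9-BBN should add anti-Markovnikov only to the monosubstituted end of the diene, and the B-alkyl Suzuki–Miyaura coupling replaces iodine with retention, giving the E trisubstituted allylic alcohol (CH3 trans to CH2OH).

Step 8
Reactants: 10 (2E)-2-[(3E,7Z)-9-(TBSO)-3,7-dimethylnona-3,7-dien-1-yl]but-2-en-1-ol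
Product: 11 {(2R,3R)-2-[(3E,7Z)-9-(TBSO)-3,7-dimethylnona-3,7-dien-1-yl]-3-methyloxiran-2-yl}methanol
Conditions: Ti(OiPr)4 (cat.), D-(−)-DET (cat.), tBuOOH, 4 Å MS, CH2Cl2, −20 °C
Reagents that add atoms: tert-butyl hydroperoxide, CC(C)(C)OO
Why: In the Sharpless asymmetric epoxidation only the alkene that carries the free allylic hydroxyl reacts, and D-(−)-DET should deliver oxygen to the face that gives the (2R,3R) epoxide, which sets C1.

Step 9
Reactants: 11 {(2R,3R)-2-[(3E,7Z)-9-(TBSO)-3,7-dimethylnona-3,7-dien-1-yl]-3-methyloxiran-2-yl}methanol; 12 vinylmagnesium bromide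
Product: 13 (2S,3R)-2-[(3E,7Z)-9-(TBSO)-3,7-dimethylnona-3,7-dien-1-yl]-3-methylpent-4-ene-1,2-diol
Conditions: 12 (excess), CuI (cat.), THF, −40 to 0 °C; H2O quench
Reagents that add atoms: none
Why: Copper-catalysed SN2 opening of a 2,3-epoxy alcohol should occur at the secondary epoxide carbon, because the other one is fully substituted, with inversion that sets C1′ as R while the C1–O bond is untouched.

Step 10
Reactants: 13 (2S,3R)-2-[(3E,7Z)-9-(TBSO)-3,7-dimethylnona-3,7-dien-1-yl]-3-methylpent-4-ene-1,2-diol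
Product: 15 (2S)-2-[(2R)-but-3-en-2-yl]-2-[(3E,7Z)-9-(TBSO)-3,7-dimethylnona-3,7-dien-1-yl]oxirane, via primary monotosylate 14 (not isolated)
Conditions: NaH, N-tosylimidazole, THF, 0 °C to rt
Reagents that add atoms: none
Why: Selective sulfonylation of the primary hydroxyl followed by intramolecular Williamson displacement by the tertiary alkoxide should give the terminal epoxide with C1 retained.

Step 11
Reactants: 15 (2S)-2-[(2R)-but-3-en-2-yl]-2-[(3E,7Z)-9-(TBSO)-3,7-dimethylnona-3,7-dien-1-yl]oxirane; 16 1-(trimethylsilyl)propyne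
Product: 18 (5R,8E,12Z)-5-[(2R)-but-3-en-2-yl]-14-(TBSO)-8,12-dimethyl-1-(trimethylsilyl)tetradeca-8,12-dien-1-yn-5-ol, via 3-lithio-1-(trimethylsilyl)propyne 17 (not isolated)
Conditions: 16, nBuLi, THF, −78 to −20 °C; then 15, DMPU, −78 °C to rt; H2O quench
Reagents that add atoms: none
Why: SN2 opening of the 2,2-disubstituted epoxide at its CH2 end by the silyl-blocked propargyllithium should install C3–C5 and regenerate the tertiary alcohol without touching C1.

Step 12
Reactants: 18 (5R,8E,12Z)-5-[(2R)-but-3-en-2-yl]-14-(TBSO)-8,12-dimethyl-1-(trimethylsilyl)tetradeca-8,12-dien-1-yn-5-ol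
Product: 19 (2Z,6E,10S)-10-[(2R)-but-3-en-2-yl]-3,7-dimethyltetradeca-2,6-dien-13-yne-1,10-diol
Conditions: Bu4NF, wet THF, 0 °C to rt
Reagents that add atoms: none
Why: Fluoride-induced desilylation should cleave the O–Si and the alkynyl C–Si bond in one operation (the descriptor at the carbinol carbon changes only because the CIP ranking of the two arms changes).

Step 13
Reactants: 19 (2Z,6E,10S)-10-[(2R)-but-3-en-2-yl]-3,7-dimethyltetradeca-2,6-dien-13-yne-1,10-diol
Product: 21 (1R,4E,7Z,11E)-1-[(2R)-but-3-en-2-yl]-4,8,12-trimethylcyclotetradeca-4,7,11-trien-1-ol, via (E)-alkenyldimethylalane bis(aluminium alkoxide) 20 (not isolated)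
Conditions: Me3Al (excess), Cp2ZrCl2 (25 mol %), CH2Cl2, 0 °C to rt; excess Me3Al stripped in vacuo; slow addition to Pd(PPh3)4 (10 mol %), THF, 50 °C, ca. 1 mM; H2O quench
Reagents that add atoms: trimethylaluminium, C[Al](C)C
Why: Proposed new method: Me3Al first turns both hydroxyls of 19 into O–AlMe2 groups and then, under Cp2ZrCl2 catalysis, adds CH3–Al syn across the terminal alkyne C4≡C5 (methyl to internal C4, aluminium to C5), so that 20 holds both the nucleophile (the E alkenylalane) and, in the aluminium-activated allylic C6–O bond, the electrophile; zerovalent palladium should ionise that bond to an η3-allyl complex over C6–C7–C8, the alkenyl group passes from aluminium to palladium, and reductive elimination forms C5–C6. The closest known reaction type is the Negishi carboalumination followed by the intermolecular Pd-catalysed alkenylalane–allyl coupling, which joins 2-methylalk-1-enylalanes to neryl- and geranyl-type electrophiles at the primary carbon with retention of both alkene geometries; new here are the intramolecular macrocyclic setting and the reliance on the aluminium alkoxide formed in situ as the leaving group. The one ring closed is the 14-membered carbocycle, in an endo mode at both ends (C4=C5 and the whole allyl unit C6–C8 become ring members), whereas attack at tertiary C8 would give a 12-membered ring with a quaternary centre and is disfavoured sterically. No stereocentre is formed: C1 and C1′ are spectators, the E geometry of C4=C5 follows from syn addition and stereoretentive transmetalation and reductive elimination, and the Z geometry of C7=C8 from nerol should hold because syn–anti exchange at the fully substituted allyl terminus C8 would need a tertiary σ-allylpalladium. Chemoselectivity rests on the much faster methylalumination of a terminal alkyne than of the mono- and trisubstituted alkenes, on the preferred transfer of alkenyl over methyl from aluminium to palladium, and on C6–O being the only allylic C–O bond present, since the side-chain allylic alcohol is added only afterwards. Slow addition at about 1 mM should keep the first-order ring closure ahead of oligomerisation.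

Step 14
Reactants: 22 propargyl alcohol
Product: 24 (2E)-3-iodo-2-methylprop-2-en-1-ol, via (E)-alkenylalane aluminium alkoxide 23 (not isolated)
Conditions: Me3Al, Cp2ZrCl2 (25 mol %), CH2Cl2, 0 °C to rt; then I2, THF, −30 °C; H2O quench
Reagents that add atoms: trimethylaluminium, C[Al](C)C; iodine, [I][I]
Why: Negishi zirconium-catalysed methylalumination (syn addition, methyl to the internal carbon) and iodinolysis with retention should give the E iodide.

Step 15
Reactants: 21 (1R,4E,7Z,11E)-1-[(2R)-but-3-en-2-yl]-4,8,12-trimethylcyclotetradeca-4,7,11-trien-1-ol; 24 (2E)-3-iodo-2-methylprop-2-en-1-ol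
Product: 26 (1R,4E,7Z,11E)-1-[(2R,5E)-7-hydroxy-6-methylhept-5-en-2-yl]-4,8,12-trimethylcyclotetradeca-4,7,11-trien-1-ol, via macrocyclic B-alkyl-9-BBN borane 25 (not isolated)
Conditions: 9-BBN, THF, rt; then 24, PdCl2(dppf) (cat.), AsPh3 (cat.), Cs2CO3, DMF/H2O, rt
Reagents that add atoms: none
Why: 9-BBN should select the only monosubstituted alkene over the three trisubstituted ring alkenes, and the B-alkyl Suzuki–Miyaura coupling joins C3′ to C4′ with retention of the E geometry of 24, with no protecting group needed.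

Compound list
1 | nerol, (2Z)-3,7-dimethylocta-2,6-dien-1-ol | CC(C)=CCC/C(C)=C\CO | starting material
2 | neryl TBS ether, tert-butyl{[(2Z)-3,7-dimethylocta-2,6-dien-1-yl]oxy}dimethylsilane | CC(C)=CCC/C(C)=C\CO[Si](C)(C)C(C)(C)C | intermediate
3 | (2E,6Z)-8-(TBSO)-2,6-dimethylocta-2,6-dien-1-ol | OC/C(C)=C/CC/C(C)=C\CO[Si](C)(C)C(C)(C)C | intermediate
4 | (2E,6Z)-8-(TBSO)-2,6-dimethylocta-2,6-dienal | O=C/C(C)=C/CC/C(C)=C\CO[Si](C)(C)C(C)(C)C | intermediate
5 | tert-butyl{[(2Z,6E)-3,7-dimethylnona-2,6,8-trien-1-yl]oxy}dimethylsilane | C=C/C(C)=C/CC/C(C)=C\CO[Si](C)(C)C(C)(C)C | intermediate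
6 | (E)-crotonaldehyde, (2E)-but-2-enal | C/C=C/C=O | starting material
7 | (2Z)-2-iodobut-2-enal | C/C=C(\I)C=O | intermediate
8 | (2Z)-2-iodobut-2-en-1-ol | C/C=C(\I)CO | intermediate
9 | 9-[(3E,7Z)-9-(TBSO)-3,7-dimethylnona-3,7-dien-1-yl]-9-borabicyclo[3.3.1]nonane | B1(CC/C(C)=C/CC/C(C)=C\CO[Si](C)(C)C(C)(C)C)C2CCCC1CCC2 | intermediate
10 | (2E)-2-[(3E,7Z)-9-(TBSO)-3,7-dimethylnona-3,7-dien-1-yl]but-2-en-1-ol | C/C=C(/CO)CC/C(C)=C/CC/C(C)=C\CO[Si](C)(C)C(C)(C)C | intermediate
11 | {(2R,3R)-2-[(3E,7Z)-9-(TBSO)-3,7-dimethylnona-3,7-dien-1-yl]-3-methyloxiran-2-yl}methanol | C[C@H]1O[C@@]1(CO)CC/C(C)=C/CC/C(C)=C\CO[Si](C)(C)C(C)(C)C | intermediate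
12 | vinylmagnesium bromide | C=C[Mg]Br | starting material
13 | (2S,3R)-2-[(3E,7Z)-9-(TBSO)-3,7-dimethylnona-3,7-dien-1-yl]-3-methylpent-4-ene-1,2-diol | OC[C@@](O)([C@H](C)C=C)CC/C(C)=C/CC/C(C)=C\CO[Si](C)(C)C(C)(C)C | intermediate
14 | primary 4-methylbenzenesulfonate of diol 13 (tertiary hydroxyl free) | Cc1ccc(cc1)S(=O)(=O)OC[C@@](O)([C@H](C)C=C)CC/C(C)=C/CC/C(C)=C\CO[Si](C)(C)C(C)(C)C | intermediate
15 | (2S)-2-[(2R)-but-3-en-2-yl]-2-[(3E,7Z)-9-(TBSO)-3,7-dimethylnona-3,7-dien-1-yl]oxirane | C1O[C@]1([C@H](C)C=C)CC/C(C)=C/CC/C(C)=C\CO[Si](C)(C)C(C)(C)C | intermediate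
16 | 1-(trimethylsilyl)propyne | CC#C[Si](C)(C)C | starting material
17 | 3-lithio-1-(trimethylsilyl)propyne | [Li]CC#C[Si](C)(C)C | intermediate
18 | (5R,8E,12Z)-5-[(2R)-but-3-en-2-yl]-14-(TBSO)-8,12-dimethyl-1-(trimethylsilyl)tetradeca-8,12-dien-1-yn-5-ol | C[Si](C)(C)C#CCC[C@@](O)([C@H](C)C=C)CC/C(C)=C/CC/C(C)=C\CO[Si](C)(C)C(C)(C)C | intermediate
19 | (2Z,6E,10S)-10-[(2R)-but-3-en-2-yl]-3,7-dimethyltetradeca-2,6-dien-13-yne-1,10-diol | C#CCC[C@@](O)([C@H](C)C=C)CC/C(C)=C/CC/C(C)=C\CO | intermediate
20 | (E)-2-methylalk-1-enyldimethylalane from 19, both oxygens as O–AlMe2 | C[Al](C)/C=C(\C)CC[C@@](O[Al](C)C)([C@H](C)C=C)CC/C(C)=C/CC/C(C)=C\CO[Al](C)C | intermediate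
21 | (1R,4E,7Z,11E)-1-[(2R)-but-3-en-2-yl]-4,8,12-trimethylcyclotetradeca-4,7,11-trien-1-ol | C/C1=C/C/C=C(\C)CC[C@@](O)([C@H](C)C=C)CC/C(C)=C/CC1 | intermediate
22 | propargyl alcohol, prop-2-yn-1-ol | C#CCO | starting material
23 | (E)-3-(dimethylalumanyl)-2-methylprop-2-en-1-ol, oxygen as O–AlMe2 | C[Al](C)/C=C(\C)CO[Al](C)C | intermediate
24 | (2E)-3-iodo-2-methylprop-2-en-1-ol | OC/C(C)=C/I | intermediate
25 | 9-BBN adduct of 21 at the terminal side-chain carbon C3′ | C/C1=C/C/C=C(\C)CC[C@@](O)([C@H](C)CCB2C3CCCC2CCC3)CC/C(C)=C/CC1 | intermediate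
26 | (1R,4E,7Z,11E)-1-[(2R,5E)-7-hydroxy-6-methylhept-5-en-2-yl]-4,8,12-trimethylcyclotetradeca-4,7,11-trien-1-ol | C/C1=C/C/C=C(\C)CC[C@@](O)([C@H](C)CC/C=C(\C)CO)CC/C(C)=C/CC1 | target

Total step count: 15. Longest linear sequence: 12 steps (1–4, 7–13, 15, from nerol).

Steps most likely to fail

Step 13. Ionisation of the aluminium alkoxide by zerovalent palladium may be too slow. Methyl instead of alkenyl may pass to the allylpalladium, or oligomerisation may outrun ring closure. The fallback sets out from 19 and comes back at 21, using known chemistry only. Methylalumination of 19 as in step 13 is quenched with iodine to give the (E)-vinyl iodide diol F1. Exchange with hexamethylditin under Pd(PPh3)4 gives the (E)-alkenyltrimethylstannane diol F2. MsCl, LiCl and 2,4,6-collidine in DMF at 0 °C should convert only the primary allylic alcohol, with retention of the Z alkene, into the stannyl allylic chloride F3. An intramolecular Stille coupling of allyl chloride and alkenylstannane (Pd2(dba)3, AsPh3, THF, high dilution) then closes C5–C6 and gives 21.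

Step 9. Attack at the secondary epoxide carbon next to the fully substituted C1 may be slow. Opening by halide, epoxide migration of the Payne type, or attack with the wrong regiochemistry could then compete. The fallback sets out from 11 and comes back at 13. Diethyl(trimethylsilylethynyl)aluminium (from trimethylsilylacetylene, nBuLi and Et2AlCl) binds the alkoxide of 11 and should deliver the slim sp nucleophile to the epoxide CH with inversion, giving the silylalkynyl diol F4. K2CO3 in MeOH removes the C-silyl group to give the terminal alkynyl diol F5. Semihydrogenation (H2, Pd/CaCO3 poisoned with Pb(OAc)2, quinoline) reduces only the alkyne and gives 13.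

Step 11. The strongly basic organolithium may deprotonate next to the epoxide and isomerise it to an allylic alcohol, or it may react through its allenyl terminus. The fallback sets out from 15 and comes back at 19, building the alkyne by homologation instead. Lithioacetonitrile (MeCN, nBuLi, THF, −78 °C), which is smaller and less basic, opens 15 at CH2 to give the γ-hydroxy nitrile F6. Diisobutylaluminium hydride followed by aqueous hydrolysis gives the γ-hydroxy aldehyde F7, which is in equilibrium with its lactol. Ohira–Bestmann homologation (dimethyl (1-diazo-2-oxopropyl)phosphonate, K2CO3, MeOH) gives the terminal alkyne silyl ether F8, and Bu4NF then gives 19.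

Further compounds
F1 | step 13 | (2Z,6E,10R,13E)-10-[(2R)-but-3-en-2-yl]-14-iodo-3,7,13-trimethyltetradeca-2,6,13-triene-1,10-diol | I/C=C(\C)CC[C@@](O)([C@H](C)C=C)CC/C(C)=C/CC/C(C)=C\CO
F2 | step 13 | (2Z,6E,10R,13E)-10-[(2R)-but-3-en-2-yl]-3,7,13-trimethyl-14-(trimethylstannyl)tetradeca-2,6,13-triene-1,10-diol | C[Sn](C)(C)/C=C(\C)CC[C@@](O)([C@H](C)C=C)CC/C(C)=C/CC/C(C)=C\CO
F3 | step 13 | (1E,5R,8E,12Z)-5-[(2R)-but-3-en-2-yl]-14-chloro-2,8,12-trimethyl-1-(trimethylstannyl)tetradeca-1,8,12-trien-5-ol | C[Sn](C)(C)/C=C(\C)CC[C@@](O)([C@H](C)C=C)CC/C(C)=C/CC/C(C)=C\CCl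
F4 | step 9 | (2S,3R)-2-[(3E,7Z)-9-(TBSO)-3,7-dimethylnona-3,7-dien-1-yl]-3-methyl-5-(trimethylsilyl)pent-4-yne-1,2-diol | OC[C@@](O)([C@H](C)C#C[Si](C)(C)C)CC/C(C)=C/CC/C(C)=C\CO[Si](C)(C)C(C)(C)C
F5 | step 9 | (2S,3R)-2-[(3E,7Z)-9-(TBSO)-3,7-dimethylnona-3,7-dien-1-yl]-3-methylpent-4-yne-1,2-diol | OC[C@@](O)([C@H](C)C#C)CC/C(C)=C/CC/C(C)=C\CO[Si](C)(C)C(C)(C)C
F6 | step 11 | (4R,7E,11Z)-4-[(2R)-but-3-en-2-yl]-13-(TBSO)-4-hydroxy-7,11-dimethyltrideca-7,11-dienenitrile | N#CCC[C@@](O)([C@H](C)C=C)CC/C(C)=C/CC/C(C)=C\CO[Si](C)(C)C(C)(C)C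
F7 | step 11 | (4R,7E,11Z)-4-[(2R)-but-3-en-2-yl]-13-(TBSO)-4-hydroxy-7,11-dimethyltrideca-7,11-dienal (open form) | O=CCC[C@@](O)([C@H](C)C=C)CC/C(C)=C/CC/C(C)=C\CO[Si](C)(C)C(C)(C)C
F8 | step 11 | (5S,8E,12Z)-5-[(2R)-but-3-en-2-yl]-14-(TBSO)-8,12-dimethyltetradeca-8,12-dien-1-yn-5-ol | C#CCC[C@@](O)([C@H](C)C=C)CC/C(C)=C/CC/C(C)=C\CO[Si](C)(C)C(C)(C)C
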